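**Plan**

Locants used: C1 = acetal CH(OAc), O2 = ring oxygen, C3 = enol-ether CH, C4, C4a = ring-fusion CH, C5/C6 = lactone CH2/C=O, C11a = CH bearing the alkenyl group, C11 = its sp2 carbon, C12 = lactone CH–O.
Enabling feature: ring A (O2–C1–C11a–C4a–C4–C3), with C4 at the ketone level, is the 6-alkoxy-2H-pyran-3(6H)-one that furfuryl alcohol gives on oxidative ring expansion; in it C11a is the β-carbon and C4a the α-carbon of an enone.
Cuts: C11–C11a and C4a–C5 (one three-component operation), C4–C12 (alkenyl triflate plus aldehyde), O–C6 (lactonisation), both acetates, and C12–C13 of the side-chain aldehyde (alkenylalane plus oxirane).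
Forward order: furan to pyranone ring A; alkenylcuprate addition and enolate alkylation; C3-enol triflate; Ni/Cr coupling and δ-lactone ring B; deprotection and diacetylation.
Stereochemistry: C1 by catalytic dynamic kinetic acylation of the racemising lactol and stereoretentive Pd etherification; C11a anti to C1–OR and C4a anti to C11a in the key step; C12 by ligand control at chromium; C1–OAc re-formed trans to C11a at the end; E-alkene by syn-carboalumination.

Key step: step 6

Assumption: the senses of induction of benzotetramisole (step 2) and of the oxazoline–sulfonamide ligand (step 12) are taken to be those that give the configurations drawn; both antipodes of each are accessible, so a mismatch is corrected by using the other antipode.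

**Route**

Step 1
Reactants: 1 furfuryl alcohol
Product: 3 6-hydroxy-2H-pyran-3(6H)-one (racemic lactol), via (Z)-5-hydroxy-4-oxopent-2-enal 2 (not isolated)
Conditions: NBS, NaHCO3, THF/H2O (4:1), 0 °C
Reagents that add atoms: water, O
Why: Achmatowicz rearrangement: bromonium-initiated oxidation of the furan and hydrolysis give the (Z)-enedione 2, whose primary hydroxyl adds to the aldehyde to close the six-membered lactol; the acetal centre is racemic and epimerises by ring–chain tautomerism, which step 2 exploits.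

Step 2
Reactants: 3 6-hydroxy-2H-pyran-3(6H)-one
Product: 4 (R)-5-oxo-5,6-dihydro-2H-pyran-2-yl 2-methylpropanoate
Conditions: (iPrCO)2O, (R)-benzotetramisole (2 mol %, antipode as per the assumption), iPr2NEt, CHCl3, 0 °C
Reagents that add atoms: isobutyric anhydride, CC(C)C(=O)OC(=O)C(C)C
Why: Isothiourea-catalysed dynamic kinetic asymmetric acylation of a configurationally labile lactol: the lactol enantiomers interconvert through 2 while the chiral acyl-isothiouronium ion acylates one of them faster, so the catalyst sets C1 (R).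

Step 3
Reactants: 4 (R)-5-oxo-5,6-dihydro-2H-pyran-2-yl 2-methylpropanoate
Product: 5 (S)-6-[(4-methoxybenzyl)oxy]-2H-pyran-3(6H)-one
Conditions: 4-MeOC6H4CH2OH (2 equiv), Pd2(dba)3·CHCl3 (2.5 mol %), PPh3 (10 mol %), CH2Cl2, 0 °C
Reagents that add atoms: 4-methoxybenzyl alcohol, COc1ccc(CO)cc1
Why: Tsuji–Trost-type allylic etherification of a pyranone ester: zerovalent palladium ionises the C1–O bond anti to the carboxylate and the alcohol attacks the η3-allyl complex at C1 anti to palladium, so the double inversion retains the C1 configuration (the descriptor changes from R to S only through the priority rules).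

Step 4
Reactants: 6 (2-bromoallyl)trimethylsilane, 7 methyl vinyl ketone
Product: 8 6-bromohept-6-en-2-one
Conditions: TiCl4, CH2Cl2, −78 °C; aqueous work-up
Reagents that add atoms: none
Why: Hosomi–Sakurai conjugate allylation: the TiCl4-activated enone is attacked by the γ-carbon of the allylsilane with loss of silicon, the vinylic bromide being carried through; no stereocentre is formed.

Step 5
Reactants: 8 6-bromohept-6-en-2-one
Product: 9 2-bromo-6,6-dimethoxyhept-1-ene
Conditions: HC(OMe)3, MeOH, TsOH·H2O (cat.), rt; NaHCO3 quench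
Reagents that add atoms: trimethyl orthoformate, COC(OC)OC; methanol, CO
Why: Acid-catalysed ketalisation driven by the orthoformate as water scavenger; the acyclic dimethyl ketal survives the organolithium and enolate steps and can later be hydrolysed far faster than the ring acetal at C1; no stereocentre.

Step 6
Reactants: 9 2-bromo-6,6-dimethoxyhept-1-ene, 5 (S)-6-[(4-methoxybenzyl)oxy]-2H-pyran-3(6H)-one
Product: 13 methyl 2-[(2S,3R,4S)-3-(6,6-dimethoxyhept-1-en-2-yl)-2-[(4-methoxybenzyl)oxy]-5-oxotetrahydro-2H-pyran-4-yl]acetate, via alkenyllithium 10 (not isolated), via lithium dialkenylcuprate 11 (not isolated), via lithium enolate 12 (not isolated)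
Conditions: 9 (2.2 equiv), t-BuLi (4.4 equiv), Et2O, −78 °C; CuBr·SMe2 (1.1 equiv), −78 → −45 °C; 5 (1.0 equiv), Et2O/THF, −78 °C; then HMPA, BrCH2CO2Me (4 equiv), −78 → −20 °C; aq NH4Cl
Reagents that add atoms: methyl bromoacetate, COC(=O)CBr
Why: Halogen–lithium exchange on 9 gives the 2-lithioalkene 10, which forms cuprate 11 with CuBr·SMe2; 11 transfers one alkenyl group to C11a of enone 5 (copper–alkene π-complex, then reductive elimination) and leaves the regiodefined C4a=C4 lithium enolate 12, which is C-alkylated at C4a by methyl bromoacetate once HMPA is added. The closest known reaction type is organocuprate addition to alkyl 2,3-dideoxy-hex-2-enopyranosid-4-uloses, combined with the tandem conjugate addition–enolate alkylation (three-component coupling) used on 4-alkoxycyclopentenones. No ring is closed; the two new C–C bonds (C11–C11a and C4a–C5) are made on the preformed ring A. C11a is set by the C1 stereocentre: the 4-methoxybenzyloxy group is pseudoaxial in the enone half-chair (anomeric effect) and the cuprate attacks axially on the opposite face, giving the 1,11a-trans product; C4a is set by the new C11a substituent, the electrophile approaching the enolate anti to the vicinal alkenyl group (11a,4a-trans). The step needs 1,4- over 1,2-addition without loss of the γ-alkoxy group (secured by the soft cuprate at −78 °C and an alkoxy rather than acyloxy group at C1) and C-alkylation at C4a without enolate equilibration to C3 (secured by regiospecific enolate generation and low-temperature trapping with a reactive α-halo ester).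

Step 7
Reactants: 13 methyl 2-[(2S,3R,4S)-3-(6,6-dimethoxyhept-1-en-2-yl)-2-[(4-methoxybenzyl)oxy]-5-oxotetrahydro-2H-pyran-4-yl]acetate
Product: 15 methyl 2-[(2S,3R,4S)-3-(6,6-dimethoxyhept-1-en-2-yl)-2-[(4-methoxybenzyl)oxy]-5-(trifluoromethylsulfonyloxy)-3,4-dihydro-2H-pyran-4-yl]acetate, via potassium enolate 14 (not isolated)
Conditions: KN(SiMe3)2 (1.1 equiv), THF, −78 °C; PhNTf2, −78 → 0 °C
Reagents that add atoms: N-phenyl-bis(trifluoromethanesulfonimide), O=S(=O)(N(c1ccccc1)S(=O)(=O)C(F)(F)F)C(F)(F)F
Why: Kinetic enolisation and O-triflation: the hindered amide base removes a proton from the unhindered, oxygen-acidified C3 methylene in preference to the tertiary C4a–H flanked by two branches (and to the less acidic ester CH2), and enolate 14 is trapped on oxygen; C4a leaves the enolisable position and no new stereocentre forms.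

Step 8
Reactants: 15 methyl 2-[(2S,3R,4S)-3-(6,6-dimethoxyhept-1-en-2-yl)-2-[(4-methoxybenzyl)oxy]-5-(trifluoromethylsulfonyloxy)-3,4-dihydro-2H-pyran-4-yl]acetate
Product: 16 methyl 2-[(2S,3R,4S)-2-[(4-methoxybenzyl)oxy]-3-(6-oxohept-1-en-2-yl)-5-(trifluoromethylsulfonyloxy)-3,4-dihydro-2H-pyran-4-yl]acetate
Conditions: PPTS (cat.), acetone/H2O (10:1), rt
Reagents that add atoms: water, O
Why: Chemoselective ketal hydrolysis: a ketone dimethyl ketal ionises orders of magnitude faster than the aldehyde-level C1 acetal, whose ring oxygen is now conjugated with an electron-poor enol triflate; no stereocentre is touched.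

Step 9
Reactants: 17 prop-2-yn-1-ol
Product: 18 1-methoxy-4-[(prop-2-yn-1-yloxy)methyl]benzene
Conditions: NaH, 4-MeOC6H4CH2Cl, Bu4NI (cat.), THF/DMF, 0 °C → rt
Reagents that add atoms: 4-methoxybenzyl chloride, COc1ccc(CCl)cc1
Why: Williamson etherification of the primary alkoxide; no stereocentre.

Step 10
Reactants: 18 1-methoxy-4-[(prop-2-yn-1-yloxy)methyl]benzene
Product: 20 (E)-5-[(4-methoxybenzyl)oxy]-4-methylpent-3-en-1-ol, via alkenyldimethylalane 19 (not isolated)
Conditions: Me3Al, Cp2ZrCl2 (0.2 equiv), CH2Cl2, 0 °C → rt; n-BuLi, THF/hexane, −78 °C; ethylene oxide, −78 → 0 °C; aq Rochelle salt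
Reagents that add atoms: trimethylaluminium, C[Al](C)C; ethylene oxide, C1CO1
Why: Negishi zirconium-catalysed carboalumination adds CH3 and Al syn across the alkyne with methyl on the internal carbon, which fixes the E trisubstituted alkene, and the derived alkenylalanate opens the oxirane with retention of alkene geometry; no stereocentre.

Step 11
Reactants: 20 (E)-5-[(4-methoxybenzyl)oxy]-4-methylpent-3-en-1-ol
Product: 21 (E)-5-[(4-methoxybenzyl)oxy]-4-methylpent-3-enal
Conditions: Dess–Martin periodinane, NaHCO3, CH2Cl2, 0 °C; used at once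
Reagents that add atoms: none
Why: Dess–Martin oxidation under buffered, non-basic conditions should give the β,γ-unsaturated aldehyde without migration of the double bond into conjugation; no stereocentre.

Step 12
Reactants: 16 methyl 2-[(2S,3R,4S)-2-[(4-methoxybenzyl)oxy]-3-(6-oxohept-1-en-2-yl)-5-(trifluoromethylsulfonyloxy)-3,4-dihydro-2H-pyran-4-yl]acetate, 21 (E)-5-[(4-methoxybenzyl)oxy]-4-methylpent-3-enal
Product: 23 bis(4-methoxybenzyl) lactone (target skeleton with rings A and B; 4-methoxybenzyl ethers at C1–O and at the primary allylic oxygen; C1 S by the priority rules with the target's spatial arrangement; C4a S; C11a R; C12 S), via hydroxy ester 22 (not isolated)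
Conditions: CrCl2 (4 equiv), NiCl2 (2 mol %), N-[2-(4-isopropyl-4,5-dihydrooxazol-2-yl)-6-methylphenyl]methanesulfonamide (4.4 equiv, antipode as per the assumption), Et3N, THF, rt, 21 (1.5 equiv); aq ethylenediamine work-up; then DBU (0.3 equiv), 4 Å MS, PhMe, 50 °C
Reagents that add atoms: none
Why: Nozaki–Hiyama–Kishi coupling then lactonisation: zerovalent nickel inserts into the C4–OTf bond, transmetalation to trivalent chromium gives a ring alkenylchromium that cannot β-eliminate its C3 oxygen and adds only to the aldehyde (methyl ketone and ester are inert), the chiral sulfonamide ligand on chromium setting C12 (S); DBU then closes δ-lactone ring B by 6-exo-trig acyl substitution of the methyl ester with retention at C12.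

Step 13
Reactants: 23 bis(4-methoxybenzyl) lactone
Product: 24 lactol diol (target skeleton with free C1–OH as an anomeric mixture and free primary allylic OH)
Conditions: DDQ (2.6 equiv), CH2Cl2/pH 7 phosphate buffer (10:1), 0 °C
Reagents that add atoms: none
Why: Oxidative cleavage of both 4-methoxybenzyl groups (benzylic hydride abstraction, then hydrolysis) under buffered neutral conditions that should leave the acid-labile enol ether–allylic lactone intact; C1 becomes an equilibrating lactol and the other stereocentres are untouched.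

Step 14
Reactants: 24 lactol diol
Product: 25 CNP0120157.1 (target)
Conditions: Ac2O, pyridine, DMAP (cat.), CH2Cl2, 0 °C
Reagents that add atoms: acetic anhydride, CC(=O)OC(C)=O
Why: Base-mediated O-acetylation of the primary alcohol and of the lactol: the anomers interconvert by ring–chain tautomerism and the more stable, more nucleophilic anomer with the hydroxyl trans (pseudoequatorial) to the C11a alkenyl group is acylated, which should give the 1,11a-trans acetate (C1 R), as is usual for 2-hydroxy-3-substituted dihydropyrans of the iridoid type; the low temperature limits enolisation at C11a in the open form.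

**Compound list**

1 | furfuryl alcohol | OCc1ccco1 | starting material
2 | (Z)-5-hydroxy-4-oxopent-2-enal | O=C/C=C\C(=O)CO | intermediate
3 | 6-hydroxy-2H-pyran-3(6H)-one (racemic) | OC1OCC(=O)C=C1 | intermediate
4 | (R)-5-oxo-5,6-dihydro-2H-pyran-2-yl 2-methylpropanoate | CC(C)C(=O)O[C@H]1OCC(=O)C=C1 | intermediate
5 | (S)-6-[(4-methoxybenzyl)oxy]-2H-pyran-3(6H)-one | COc1ccc(CO[C@H]2OCC(=O)C=C2)cc1 | intermediate
6 | (2-bromoallyl)trimethylsilane | C=C(Br)C[Si](C)(C)C | starting material
7 | methyl vinyl ketone | CC(=O)C=C | starting material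
8 | 6-bromohept-6-en-2-one | CC(=O)CCCC(Br)=C | intermediate
9 | 2-bromo-6,6-dimethoxyhept-1-ene | C=C(Br)CCCC(C)(OC)OC | intermediate
10 | (6,6-dimethoxyhept-1-en-2-yl)lithium | [Li]C(=C)CCCC(C)(OC)OC | intermediate
11 | lithium bis(6,6-dimethoxyhept-1-en-2-yl)cuprate | [Li+].C=C(CCCC(C)(OC)OC)[Cu-]C(=C)CCCC(C)(OC)OC | intermediate
12 | lithium (5R,6S)-5-(6,6-dimethoxyhept-1-en-2-yl)-6-[(4-methoxybenzyl)oxy]-5,6-dihydro-2H-pyran-3-olate | C=C(CCCC(C)(OC)OC)[C@@H]1[C@@H](OCc2ccc(OC)cc2)OCC(O[Li])=C1 | intermediate
13 | methyl 2-[(2S,3R,4S)-3-(6,6-dimethoxyhept-1-en-2-yl)-2-[(4-methoxybenzyl)oxy]-5-oxotetrahydro-2H-pyran-4-yl]acetate | C=C(CCCC(C)(OC)OC)[C@@H]1[C@@H](OCc2ccc(OC)cc2)OCC(=O)[C@H]1CC(=O)OC | intermediate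
14 | potassium (2S,3R,4S)-3-(6,6-dimethoxyhept-1-en-2-yl)-4-(2-methoxy-2-oxoethyl)-2-[(4-methoxybenzyl)oxy]-3,4-dihydro-2H-pyran-5-olate | C=C(CCCC(C)(OC)OC)[C@@H]1[C@@H](OCc2ccc(OC)cc2)OC=C(O[K])[C@H]1CC(=O)OC | intermediate
15 | methyl 2-[(2S,3R,4S)-3-(6,6-dimethoxyhept-1-en-2-yl)-2-[(4-methoxybenzyl)oxy]-5-(trifluoromethylsulfonyloxy)-3,4-dihydro-2H-pyran-4-yl]acetate | C=C(CCCC(C)(OC)OC)[C@@H]1[C@@H](OCc2ccc(OC)cc2)OC=C(OS(=O)(=O)C(F)(F)F)[C@H]1CC(=O)OC | intermediate
16 | methyl 2-[(2S,3R,4S)-2-[(4-methoxybenzyl)oxy]-3-(6-oxohept-1-en-2-yl)-5-(trifluoromethylsulfonyloxy)-3,4-dihydro-2H-pyran-4-yl]acetate | C=C(CCCC(C)=O)[C@@H]1[C@@H](OCc2ccc(OC)cc2)OC=C(OS(=O)(=O)C(F)(F)F)[C@H]1CC(=O)OC | intermediate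
17 | prop-2-yn-1-ol | C#CCO | starting material
18 | 1-methoxy-4-[(prop-2-yn-1-yloxy)methyl]benzene | C#CCOCc1ccc(OC)cc1 | intermediate
19 | (E)-{3-[(4-methoxybenzyl)oxy]-2-methylprop-1-en-1-yl}dimethylalane | C[Al](C)/C=C(\C)COCc1ccc(OC)cc1 | intermediate
20 | (E)-5-[(4-methoxybenzyl)oxy]-4-methylpent-3-en-1-ol | OCC/C=C(\C)COCc1ccc(OC)cc1 | intermediate
21 | (E)-5-[(4-methoxybenzyl)oxy]-4-methylpent-3-enal | O=CC/C=C(\C)COCc1ccc(OC)cc1 | intermediate
22 | methyl 2-[(2S,3R,4S)-5-[(1S,3E)-1-hydroxy-5-[(4-methoxybenzyl)oxy]-4-methylpent-3-en-1-yl]-2-[(4-methoxybenzyl)oxy]-3-(6-oxohept-1-en-2-yl)-3,4-dihydro-2H-pyran-4-yl]acetate | C=C(CCCC(C)=O)[C@@H]1[C@@H](OCc2ccc(OC)cc2)OC=C([C@@H](O)C/C=C(\C)COCc2ccc(OC)cc2)[C@H]1CC(=O)OC | intermediate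
23 | bis(4-methoxybenzyl) lactone: target skeleton with C1–O and the primary allylic oxygen as 4-methoxybenzyl ethers | C=C(CCCC(C)=O)[C@@H]1[C@@H](OCc2ccc(OC)cc2)OC=C2[C@H](C/C=C(\C)COCc3ccc(OC)cc3)OC(=O)C[C@H]21 | intermediate
24 | lactol diol: target skeleton with free C1–OH (anomeric mixture) and free primary allylic OH | C=C(CCCC(C)=O)[C@@H]1C(O)OC=C2[C@H](C/C=C(\C)CO)OC(=O)C[C@H]21 | intermediate
25 | CNP0120157.1, the (1R,4aS,11aR,12S) diacetate | C=C(CCCC(C)=O)[C@@H]1[C@@H](OC(C)=O)OC=C2[C@H](C/C=C(\C)COC(C)=O)OC(=O)C[C@H]21 | target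

**Step count and risks**

Total steps: 14. Longest linear sequence: 9 (steps 1, 2, 3, 6, 7, 8, 12, 13, 14).

The three steps most likely to fail:

Step 7. The enolisation may lose regiocontrol: deprotonation at C4a, or proton exchange during the slow O-triflation, would give the tetrasubstituted C4=C4a enol triflate. The fallback sets out from 13 and replaces kinetic deprotonation by thermodynamic enol silylation (Me3SiCl, Et3N, DMF, 80 °C). This should favour the oxygen-substituted, less strained C3=C4 isomer and give methyl 2-[(2S,3R,4S)-3-(6,6-dimethoxyhept-1-en-2-yl)-2-[(4-methoxybenzyl)oxy]-5-(trimethylsilyloxy)-3,4-dihydro-2H-pyran-4-yl]acetate F1 after chromatographic removal of any regioisomer, which is hydrolysed back to 13. Fluoride-mediated exchange (CsF, PhNTf2, DME, rt) then converts F1 regiospecifically into 15, where the route is rejoined.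

Step 12. Facial selectivity at C12 may be insufficient, and the double bond of aldehyde 21 may migrate under the Lewis-acidic conditions. The fallback sets out from 15, in which the methyl ketone is still masked. Ligand-free Ni/Cr coupling with 21 gives the C12-epimeric hydroxy ester ketal F2. Dess–Martin oxidation gives the vinylogous ester ketone F3. Corey–Bakshi–Shibata reduction with the (R)-oxazaborolidine and catecholborane, the branched alkenyl group acting as the large substituent, should give the (12S)-alcohol F4. DBU lactonisation gives the lactone ketal F5, and PPTS in acetone/water returns the route to 23.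

Step 6. The copper-containing enolate may alkylate sluggishly or unselectively: proton transfer, O-alkylation, or coupling of residual alkenylcopper with the bromoester. The fallback sets out from 5 and cuprate 11. Conjugate addition in the presence of Me3SiCl gives the isolated (2S,3R)-3-(6,6-dimethoxyhept-1-en-2-yl)-2-[(4-methoxybenzyl)oxy]-5-(trimethylsilyloxy)-3,6-dihydro-2H-pyran F6. MeLi in THF regenerates the copper-free lithium enolate 12, which is alkylated with methyl bromoacetate and HMPA to rejoin the route at 13.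

**Further compounds**

F1 | step 7 | methyl 2-[(2S,3R,4S)-3-(6,6-dimethoxyhept-1-en-2-yl)-2-[(4-methoxybenzyl)oxy]-5-(trimethylsilyloxy)-3,4-dihydro-2H-pyran-4-yl]acetate | C=C(CCCC(C)(OC)OC)[C@@H]1[C@@H](OCc2ccc(OC)cc2)OC=C(O[Si](C)(C)C)[C@H]1CC(=O)OC
F2 | step 12 | methyl 2-[(2S,3R,4S)-3-(6,6-dimethoxyhept-1-en-2-yl)-5-[(3E)-1-hydroxy-5-[(4-methoxybenzyl)oxy]-4-methylpent-3-en-1-yl]-2-[(4-methoxybenzyl)oxy]-3,4-dihydro-2H-pyran-4-yl]acetate (C12 epimers) | C=C(CCCC(C)(OC)OC)[C@@H]1[C@@H](OCc2ccc(OC)cc2)OC=C(C(O)C/C=C(\C)COCc2ccc(OC)cc2)[C@H]1CC(=O)OC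
F3 | step 12 | methyl 2-[(2S,3R,4S)-3-(6,6-dimethoxyhept-1-en-2-yl)-5-[(3E)-5-[(4-methoxybenzyl)oxy]-4-methylpent-3-enoyl]-2-[(4-methoxybenzyl)oxy]-3,4-dihydro-2H-pyran-4-yl]acetate | C=C(CCCC(C)(OC)OC)[C@@H]1[C@@H](OCc2ccc(OC)cc2)OC=C(C(=O)C/C=C(\C)COCc2ccc(OC)cc2)[C@H]1CC(=O)OC
F4 | step 12 | methyl 2-[(2S,3R,4S)-3-(6,6-dimethoxyhept-1-en-2-yl)-5-[(1S,3E)-1-hydroxy-5-[(4-methoxybenzyl)oxy]-4-methylpent-3-en-1-yl]-2-[(4-methoxybenzyl)oxy]-3,4-dihydro-2H-pyran-4-yl]acetate | C=C(CCCC(C)(OC)OC)[C@@H]1[C@@H](OCc2ccc(OC)cc2)OC=C([C@@H](O)C/C=C(\C)COCc2ccc(OC)cc2)[C@H]1CC(=O)OC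
F5 | step 12 | dimethyl ketal of bis(4-methoxybenzyl) lactone 23 | C=C(CCCC(C)(OC)OC)[C@@H]1[C@@H](OCc2ccc(OC)cc2)OC=C2[C@H](C/C=C(\C)COCc3ccc(OC)cc3)OC(=O)C[C@H]21
F6 | step 6 | (2S,3R)-3-(6,6-dimethoxyhept-1-en-2-yl)-2-[(4-methoxybenzyl)oxy]-5-(trimethylsilyloxy)-3,6-dihydro-2H-pyran | C=C(CCCC(C)(OC)OC)[C@@H]1[C@@H](OCc2ccc(OC)cc2)OCC(O[Si](C)(C)C)=C1
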